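**Retrosynthetic overview**

1. Target ⇐ tri-O-benzyl alkenyl lactone by one hydrogenation (C2'=C3' alkene and three benzyl ethers) ⇐ cross-metathesis at C2'=C3' of a 3-allyl lactone with (S)-dec-9-en-3-yl benzyl ether, itself from (S)-1,2-epoxybutane (source of C9') and 6-bromohex-1-ene.
2. 3-Allyl lactone ⇐ δ-hydroxy ester by lactonisation (O2–C1), which closes ring B, the only ring the route forms ⇐ arylacetaldehyde by reagent-controlled allylboration (C3–C1' bond, C3 set by the isopinocampheyl groups).
3. Arylacetaldehyde ⇐ homophthalate diester ⇐ key disconnection at C4a–C4 and C8a–C1: in ring A the neighbouring carbons C4a and C8a carry the C4 methylene and the C1 carboxyl, and C8, next to C8a, carries oxygen, which is the pattern left when a 3-alkoxyaryne is inserted into a C–C bond of malonate.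
4. Aryne precursor (ortho-silyl aryl triflate) ⇐ 3,5-bis(benzyloxy)phenol by ortho-bromination, O-silylation and retro-Brook shift/triflation.
5. Ring order: ring A (benzene) is bought; ring B (δ-lactone) is closed in step 7.

Key step: step 4

Remark: the ring oxygens and the side-chain hydroxyl are carried as benzyl ethers, so that one neutral hydrogenation, which also saturates the metathesis alkene, ends the route. 3,5-Bis(benzyloxy)phenol is taken to be a catalogue compound. Locants C1–C8a refer to the isochroman-1-one core and C1'–C11' to the side chain.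

**Route**

Step 1
Reactants: 1 3,5-bis(benzyloxy)phenol
Product: 2 3,5-bis(benzyloxy)-2-bromophenol
Conditions: NBS (1.0 equiv), CH2Cl2, −78 °C → rt
Reagents that add atoms: N-bromosuccinimide, O=C1CCC(=O)N1Br
Why: Electrophilic aromatic bromination of an activated phenol, expected at one of the two equivalent positions ortho to OH because NBS is delivered through hydrogen bonding to the phenol in CH2Cl2 and the position between the two benzyloxy groups is the most hindered; one equivalent at low temperature limits dibromination.

Step 2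
Reactants: 2 3,5-bis(benzyloxy)-2-bromophenol
Product: 3 [3,5-bis(benzyloxy)-2-bromophenoxy]trimethylsilane
Conditions: (Me3Si)2NH, THF, 70 °C; volatiles removed
Reagents that add atoms: hexamethyldisilazane, C[Si](C)(C)N[Si](C)(C)C
Why: O-Silylation of the phenol by hexamethyldisilazane gives the aryl trimethylsilyl ether with ammonia as the only by-product, so the crude material can go straight into the next step.

Step 3
Reactants: 3 [3,5-bis(benzyloxy)-2-bromophenoxy]trimethylsilane
Product: 6 3,5-bis(benzyloxy)-2-(trimethylsilyl)phenyl trifluoromethanesulfonate, via aryllithium 4 (not isolated), via lithium silylphenoxide 5 (not isolated)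
Conditions: n-BuLi (1.1 equiv), THF, −100 °C → −80 °C; then Tf2O (1.2 equiv), −100 °C → rt
Reagents that add atoms: trifluoromethanesulfonic anhydride, O=S(=O)(OS(=O)(=O)C(F)(F)F)C(F)(F)F; n-butyllithium, [Li]CCCC (lithium stays only in intermediates 4 and 5)
Why: Bromine–lithium exchange at −100 °C outruns attack of n-BuLi on the benzyl ethers, the ortho-lithiated silyl ether 4 undergoes the 1,3-O→C silyl shift (retro-Brook rearrangement) to phenoxide 5, and the phenoxide is triflated on oxygen by Tf2O.

Step 4
Reactants: 6 3,5-bis(benzyloxy)-2-(trimethylsilyl)phenyl trifluoromethanesulfonate; 7 dimethyl malonate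
Product: 13 methyl 2,4-bis(benzyloxy)-6-(2-methoxy-2-oxoethyl)benzoate, via caesium malonate 8 (not isolated), via aryne 9 (not isolated), via aryl caesium adduct 10 (not isolated), via benzocyclobutenoxide 11 (not isolated), via caesium ester enolate 12 (not isolated)
Conditions: CsF (3.0 equiv), 7 (2.0 equiv), MeCN, 60 °C
Reagents that add atoms: caesium fluoride, [Cs+].[F-] (caesium stays only in intermediates 8, 10, 11 and 12)
Why: Fluoride attacks silicon in 6 and triflate leaves to give aryne 9, while the basic medium converts 7 into caesium malonate 8. Carbanion 8 adds to the aryne carbon remote from the neighbouring benzyloxy group (the future C4a), which places the charge of aryl anion 10 on the carbon flanked by that benzyloxy group (the future C8a); this anion adds to one ester carbonyl in a 4-exo-trig closure to the transient benzocyclobutenoxide 11, whose four-membered ring fragments to the ester-stabilised benzylic enolate 12, and proton transfer from excess 7 gives 13. The aryne thus ends up inserted into a C–C bond of the malonate, so that the C4a–C4 and C8a–C1 bonds are formed in one operation. The closest known reaction type is the σ-insertion of arynes into malonates and β-keto esters (aryne acyl-alkylation). No ring of the target is closed (the four-membered ring is only transient) and no stereocentre is formed. The selectivity needed is the regiochemistry of the first addition: the inductively withdrawing benzyloxy group beside the triple bond distorts the aryne and stabilises negative charge on the adjacent carbon, so attack at the distal carbon is expected, the second benzyloxy group being too remote to oppose it, and excess malonate keeps 13, which has an acidic benzylic CH2, from being arylated a second time.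

Step 5
Reactants: 13 methyl 2,4-bis(benzyloxy)-6-(2-methoxy-2-oxoethyl)benzoate
Product: 15 methyl 2,4-bis(benzyloxy)-6-(2-oxoethyl)benzoate, via aluminium hemiacetal 14 (not isolated)
Conditions: iBu2AlH (1.1 equiv), toluene, −78 °C; MeOH quench at −78 °C, aq. KNaC4H4O6 (potassium sodium tartrate); used crude
Reagents that add atoms: diisobutylaluminium hydride, CC(C)C[AlH]CC(C)C (aluminium and the isobutyl groups stay only in intermediate 14)
Why: Partial reduction of an ester with DIBAL-H, in which the unhindered aliphatic ester should react in preference to the aryl ester (flanked by two ortho substituents, twisted and electron-rich) and the tetrahedral aluminium hemiacetal 14 holds until the cold quench, so that the aldehyde is not reduced further.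

Step 6
Reactants: 15 methyl 2,4-bis(benzyloxy)-6-(2-oxoethyl)benzoate
Product: 17 methyl 2,4-bis(benzyloxy)-6-[(2R)-2-hydroxypent-4-en-1-yl]benzoate, via borinate 16 (not isolated)
Conditions: B-allyldiisopinocampheylborane built from (−)-α-pinene (preformed, magnesium-salt-free solution, 1.3 equiv), Et2O, −78 °C; then 3 M NaOH, 30% H2O2, 0 °C → rt
Reagents that add atoms: B-allyldiisopinocampheylborane from (−)-α-pinene, C=CCB([C@H]1C[C@H]2C[C@@H]([C@@H]1C)C2(C)C)[C@H]1C[C@H]2C[C@@H]([C@@H]1C)C2(C)C (boron and the isopinocampheyl groups stay only in intermediate 16)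
Why: Brown allylboration, in which allyl is transferred through a closed chair-like six-membered transition state and the isopinocampheyl groups built from (−)-α-pinene, the antipodes of those that direct allyl to the Si face of aldehydes, should direct it to the Re face and so give the 2R carbinol (C3 of the target); at −78 °C the salt-free reagent should add faster than the arylacetaldehyde enolises and should leave the hindered aryl ester and the benzyl ethers alone, and the oxidative work-up cleaves borinate 16.

Step 7
Reactants: 17 methyl 2,4-bis(benzyloxy)-6-[(2R)-2-hydroxypent-4-en-1-yl]benzoate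
Product: 18 (3R)-3-allyl-6,8-bis(benzyloxy)isochroman-1-one
Conditions: p-TsOH·H2O (10 mol%), toluene, 80 °C
Reagents that add atoms: none
Why: Acid-catalysed intramolecular transesterification (6-exo-trig lactonisation) closes ring B by forming the O2–C1 bond; the C3–O bond is not broken, so the 3R configuration is kept, and any lactone already formed during the basic work-up of step 6 converges here.

Step 8
Reactants: 19 6-bromohex-1-ene; 20 (S)-1,2-epoxybutane
Product: 22 (3S)-dec-9-en-3-ol, via Grignard reagent 21 (not isolated)
Conditions: Mg, THF, rt; then CuI (10 mol%), 20, THF, −30 °C → 0 °C; 1 M HCl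
Reagents that add atoms: magnesium, [Mg] (stays only in intermediate 21)
Why: Grignard formation (kept at room temperature to limit cyclisation of the hexenyl chain) followed by copper-catalysed SN2 opening of the terminal epoxide at its CH2 carbon; the C–O bond at the stereocentre is not touched, so the S configuration of 20 becomes the 3S carbinol (C9' of the target).

Step 9
Reactants: 22 (3S)-dec-9-en-3-ol
Product: 23 (S)-{[(dec-9-en-3-yl)oxy]methyl}benzene
Conditions: NaH (1.5 equiv), BnBr (1.3 equiv), Bu4NI (cat.), THF/DMF, 0 °C → rt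
Reagents that add atoms: benzyl bromide, BrCc1ccccc1
Why: Williamson etherification of the sodium alkoxide with benzyl bromide, the stereocentre being a spectator; the benzyl ether tolerates the ruthenium carbene of step 10 and falls together with the aryl benzyl ethers at the end.

Step 10
Reactants: 18 (3R)-3-allyl-6,8-bis(benzyloxy)isochroman-1-one; 23 (S)-{[(dec-9-en-3-yl)oxy]methyl}benzene
Product: 24 (3R)-6,8-bis(benzyloxy)-3-[(2E,9S)-9-(benzyloxy)undec-2-en-1-yl]isochroman-1-one
Conditions: 23 (3 equiv), second-generation Grubbs catalyst RuCl2(=CHPh)(H2IMes)(PCy3) (5 mol%), CH2Cl2, 40 °C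
Reagents that add atoms: none
Why: Olefin cross-metathesis between two unhindered monosubstituted alkenes, driven by loss of ethene, in which an excess of the simpler partner 23 should channel lactone 18 into the cross product (the homodimer of 23 re-enters the cycle by secondary metathesis); the E alkene should predominate, its geometry is of no consequence because it is hydrogenated next, and both stereocentres are remote from the reacting carbons.

Step 11
Reactants: 24 (3R)-6,8-bis(benzyloxy)-3-[(2E,9S)-9-(benzyloxy)undec-2-en-1-yl]isochroman-1-one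
Product: 25 (3R)-6,8-dihydroxy-3-[(9S)-9-hydroxyundecyl]isochroman-1-one
Conditions: H2 (1 atm), 10% Pd/C, EtOH/EtOAc, rt
Reagents that add atoms: none
Why: Heterogeneous catalytic hydrogenation saturates the C2'=C3' alkene and hydrogenolyses the two aryl benzyl ethers and the secondary alkyl benzyl ether in one operation, while the lactone, whose C3–O bond is homobenzylic and homoallylic and neither benzylic nor allylic, and both stereocentres are left untouched.

**Compound list**

1 | 3,5-bis(benzyloxy)phenol | Oc1cc(OCc2ccccc2)cc(OCc2ccccc2)c1 | starting material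
2 | 3,5-bis(benzyloxy)-2-bromophenol | Oc1cc(OCc2ccccc2)cc(OCc2ccccc2)c1Br | intermediate
3 | [3,5-bis(benzyloxy)-2-bromophenoxy]trimethylsilane | C[Si](C)(C)Oc1cc(OCc2ccccc2)cc(OCc2ccccc2)c1Br | intermediate
4 | {2,4-bis(benzyloxy)-6-[(trimethylsilyl)oxy]phenyl}lithium | C[Si](C)(C)Oc1cc(OCc2ccccc2)cc(OCc2ccccc2)c1[Li] | intermediate
5 | lithium 3,5-bis(benzyloxy)-2-(trimethylsilyl)phenoxide | [Li]Oc1cc(OCc2ccccc2)cc(OCc2ccccc2)c1[Si](C)(C)C | intermediate
6 | 3,5-bis(benzyloxy)-2-(trimethylsilyl)phenyl trifluoromethanesulfonate | C[Si](C)(C)c1c(OCc2ccccc2)cc(OCc2ccccc2)cc1OS(=O)(=O)C(F)(F)F | intermediate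
7 | dimethyl malonate | COC(=O)CC(=O)OC | starting material
8 | caesium dimethyl malonate (dimethyl 2-caesiomalonate) | COC(=O)C([Cs])C(=O)OC | intermediate
9 | 3,5-bis(benzyloxy)benzyne (3,5-bis(benzyloxy)-1,2-didehydrobenzene) | C1#CC(OCc2ccccc2)=CC(OCc2ccccc2)=C1 | intermediate
10 | dimethyl 2-[3,5-bis(benzyloxy)-2-caesiophenyl]malonate | COC(=O)C(C(=O)OC)c1cc(OCc2ccccc2)cc(OCc2ccccc2)c1[Cs] | intermediate
11 | caesium 3,5-bis(benzyloxy)-7-methoxy-8-(methoxycarbonyl)bicyclo[4.2.0]octa-1,3,5-trien-7-olate | COC(=O)C1c2cc(OCc3ccccc3)cc(OCc3ccccc3)c2C1(OC)O[Cs] | intermediate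
12 | methyl 2,4-bis(benzyloxy)-6-(1-caesio-2-methoxy-2-oxoethyl)benzoate (caesium enolate of 13) | COC(=O)C([Cs])c1cc(OCc2ccccc2)cc(OCc2ccccc2)c1C(=O)OC | intermediate
13 | methyl 2,4-bis(benzyloxy)-6-(2-methoxy-2-oxoethyl)benzoate | COC(=O)Cc1cc(OCc2ccccc2)cc(OCc2ccccc2)c1C(=O)OC | intermediate
14 | methyl 2,4-bis(benzyloxy)-6-{2-[(diisobutylalumanyl)oxy]-2-methoxyethyl}benzoate | COC(O[Al](CC(C)C)CC(C)C)Cc1cc(OCc2ccccc2)cc(OCc2ccccc2)c1C(=O)OC | intermediate
15 | methyl 2,4-bis(benzyloxy)-6-(2-oxoethyl)benzoate | O=CCc1cc(OCc2ccccc2)cc(OCc2ccccc2)c1C(=O)OC | intermediate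
16 | diisopinocampheylborinate of 17: methyl 2,4-bis(benzyloxy)-6-[(2R)-2-{[bis(isopinocampheyl)boranyl]oxy}pent-4-en-1-yl]benzoate, isopinocampheyl groups from (−)-α-pinene | C=CC[C@@H](OB([C@H]1C[C@H]2C[C@@H]([C@@H]1C)C2(C)C)[C@H]1C[C@H]2C[C@@H]([C@@H]1C)C2(C)C)Cc1cc(OCc2ccccc2)cc(OCc2ccccc2)c1C(=O)OC | intermediate
17 | methyl 2,4-bis(benzyloxy)-6-[(2R)-2-hydroxypent-4-en-1-yl]benzoate | C=CC[C@@H](O)Cc1cc(OCc2ccccc2)cc(OCc2ccccc2)c1C(=O)OC | intermediate
18 | (3R)-3-allyl-6,8-bis(benzyloxy)isochroman-1-one | C=CC[C@@H]1Cc2cc(OCc3ccccc3)cc(OCc3ccccc3)c2C(=O)O1 | intermediate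
19 | 6-bromohex-1-ene | C=CCCCCBr | starting material
20 | (S)-1,2-epoxybutane [(2S)-2-ethyloxirane] | CC[C@H]1CO1 | starting material
21 | hex-5-en-1-ylmagnesium bromide | C=CCCCC[Mg]Br | intermediate
22 | (3S)-dec-9-en-3-ol | CC[C@H](O)CCCCCC=C | intermediate
23 | (S)-{[(dec-9-en-3-yl)oxy]methyl}benzene | CC[C@H](OCc1ccccc1)CCCCCC=C | intermediate
24 | (3R)-6,8-bis(benzyloxy)-3-[(2E,9S)-9-(benzyloxy)undec-2-en-1-yl]isochroman-1-one | CC[C@H](OCc1ccccc1)CCCCC/C=C/C[C@@H]1Cc2cc(OCc3ccccc3)cc(OCc3ccccc3)c2C(=O)O1 | intermediate
25 | (3R)-6,8-dihydroxy-3-[(9S)-9-hydroxyundecyl]isochroman-1-one | CC[C@H](O)CCCCCCCC[C@@H]1Cc2cc(O)cc(O)c2C(=O)O1 | target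

**Step count and risks**

Total step count: 11. Longest linear sequence: 9 steps (steps 1 to 7, then 10 and 11, from compound 1); the side chain takes steps 8 and 9.

Steps most likely to fail:

1. Step 4 (aryne insertion). What may go wrong: protonation of aryl anion 10 before the acyl transfer (plain α-arylation of the malonate), a second arylation of 13 at its benzylic CH2, or erosion of the regioselectivity of addition to aryne 9. The fallback builds the two ortho carbon substituents by carboxylation, cross-coupling and oxidative cleavage instead of aryne insertion; it sets out from compound 2 and comes back to the route at compound 15, so that steps 2 to 5 are bypassed. Phenol 2 is protected (MOMCl, iPr2NEt, CH2Cl2) as 1,5-bis(benzyloxy)-2-bromo-3-(methoxymethoxy)benzene F1. Bromine–lithium exchange (n-BuLi, THF, −78 °C) gives [2,4-bis(benzyloxy)-6-(methoxymethoxy)phenyl]lithium F2, which is quenched with methyl chloroformate to methyl 2,4-bis(benzyloxy)-6-(methoxymethoxy)benzoate F3. HCl in MeOH removes the acetal to give methyl 2,4-bis(benzyloxy)-6-hydroxybenzoate F4, and Tf2O/pyridine gives methyl 2,4-bis(benzyloxy)-6-{[(trifluoromethyl)sulfonyl]oxy}benzoate F5. Stille coupling with allyltributylstannane (Pd(PPh3)4, LiCl, DMF, 90 °C) should give methyl 2-allyl-4,6-bis(benzyloxy)benzoate F6, and Lemieux–Johnson cleavage (OsO4 cat., NaIO4, 2,6-lutidine, dioxane/H2O) gives 15.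

2. Step 5 (partial reduction). What may go wrong: over-reduction to the primary alcohol, which would lactonise onto the aryl ester, competing attack on the aryl ester, or aldol self-condensation of the arylacetaldehyde during work-up. The fallback changes the acyl derivative that is reduced; it sets out from compound 13 and comes back at compound 15. Selective saponification of the unhindered aliphatic ester (LiOH, 1.05 equiv, THF/H2O, 0 °C) should give 2-[3,5-bis(benzyloxy)-2-(methoxycarbonyl)phenyl]acetic acid F7. Coupling with N,O-dimethylhydroxylamine hydrochloride (EDC·HCl, HOBt, iPr2NEt, CH2Cl2) gives the Weinreb amide methyl 2,4-bis(benzyloxy)-6-{2-[methoxy(methyl)amino]-2-oxoethyl}benzoate F8. Reduction with Cp2Zr(H)Cl in THF at rt, which takes tertiary amides to aldehydes and leaves esters alone, returns 15.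

3. Step 10 (cross-metathesis). What may go wrong: homodimerisation of lactone 18 competing with the cross reaction, incomplete conversion, or migration of the double bond along the chain by ruthenium hydride species, which would shorten the chain. The fallback attaches the whole saturated side chain to the aldehyde by a catalytic enantioselective alkylzinc addition instead of allylation and metathesis; it sets out from compound 15 and comes back at compound 25.
   - Side chain: 7-bromohept-1-ene F9 is converted (Mg, THF) into hept-6-en-1-ylmagnesium bromide F10, which opens epoxide 20 under CuI catalysis to (3S)-undec-10-en-3-ol F11. Benzylation as in step 9 gives (S)-{[(undec-10-en-3-yl)oxy]methyl}benzene F12.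
   - Zinc reagent: hydroboration of F12 with Et2BH (Et2O, 0 °C → rt) gives [(9S)-9-(benzyloxy)undecyl]diethylborane F13. Boron–zinc exchange with neat Et2Zn, in which two molecules of F13 deliver their alkyl groups to one zinc and Et3B and excess Et2Zn are pumped off, gives bis[(9S)-9-(benzyloxy)undecyl]zinc F14.
   - Coupling: addition of F14 to 15 with Ti(OiPr)4 and (1S,2S)-1,2-bis(trifluoromethanesulfonamido)cyclohexane (8 mol%) in toluene at −20 °C should give methyl 2,4-bis(benzyloxy)-6-[(2R,11S)-11-(benzyloxy)-2-hydroxytridecyl]benzoate F15. The (1S,2S) ligand is the antipode of the one known to deliver alkyl groups to the Si face, so Re-face attack is expected.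
   - End: lactonisation with catalytic p-TsOH gives (3R)-6,8-bis(benzyloxy)-3-[(9S)-9-(benzyloxy)undecyl]isochroman-1-one F16, and the conditions of step 11 remove the three benzyl groups to give 25.

**Further compounds**

F1 | step 4 | 1,5-bis(benzyloxy)-2-bromo-3-(methoxymethoxy)benzene | COCOc1cc(OCc2ccccc2)cc(OCc2ccccc2)c1Br
F2 | step 4 | [2,4-bis(benzyloxy)-6-(methoxymethoxy)phenyl]lithium | COCOc1cc(OCc2ccccc2)cc(OCc2ccccc2)c1[Li]
F3 | step 4 | methyl 2,4-bis(benzyloxy)-6-(methoxymethoxy)benzoate | COCOc1cc(OCc2ccccc2)cc(OCc2ccccc2)c1C(=O)OC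
F4 | step 4 | methyl 2,4-bis(benzyloxy)-6-hydroxybenzoate | Oc1cc(OCc2ccccc2)cc(OCc2ccccc2)c1C(=O)OC
F5 | step 4 | methyl 2,4-bis(benzyloxy)-6-{[(trifluoromethyl)sulfonyl]oxy}benzoate | COC(=O)c1c(OCc2ccccc2)cc(OCc2ccccc2)cc1OS(=O)(=O)C(F)(F)F
F6 | step 4 | methyl 2-allyl-4,6-bis(benzyloxy)benzoate | C=CCc1cc(OCc2ccccc2)cc(OCc2ccccc2)c1C(=O)OC
F7 | step 5 | 2-[3,5-bis(benzyloxy)-2-(methoxycarbonyl)phenyl]acetic acid | OC(=O)Cc1cc(OCc2ccccc2)cc(OCc2ccccc2)c1C(=O)OC
F8 | step 5 | methyl 2,4-bis(benzyloxy)-6-{2-[methoxy(methyl)amino]-2-oxoethyl}benzoate | CON(C)C(=O)Cc1cc(OCc2ccccc2)cc(OCc2ccccc2)c1C(=O)OC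
F9 | step 10 | 7-bromohept-1-ene | C=CCCCCCBr
F10 | step 10 | hept-6-en-1-ylmagnesium bromide | C=CCCCCC[Mg]Br
F11 | step 10 | (3S)-undec-10-en-3-ol | CC[C@H](O)CCCCCCC=C
F12 | step 10 | (S)-{[(undec-10-en-3-yl)oxy]methyl}benzene | CC[C@H](OCc1ccccc1)CCCCCCC=C
F13 | step 10 | [(9S)-9-(benzyloxy)undecyl]diethylborane | CC[C@H](OCc1ccccc1)CCCCCCCCB(CC)CC
F14 | step 10 | bis[(9S)-9-(benzyloxy)undecyl]zinc | CC[C@H](OCc1ccccc1)CCCCCCCC[Zn]CCCCCCCC[C@H](CC)OCc1ccccc1
F15 | step 10 | methyl 2,4-bis(benzyloxy)-6-[(2R,11S)-11-(benzyloxy)-2-hydroxytridecyl]benzoate | CC[C@H](OCc1ccccc1)CCCCCCCC[C@@H](O)Cc1cc(OCc2ccccc2)cc(OCc2ccccc2)c1C(=O)OC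
F16 | step 10 | (3R)-6,8-bis(benzyloxy)-3-[(9S)-9-(benzyloxy)undecyl]isochroman-1-one | CC[C@H](OCc1ccccc1)CCCCCCCC[C@@H]1Cc2cc(OCc3ccccc3)cc(OCc3ccccc3)c2C(=O)O1
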